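**Strategy.** The target is cut at the two C–O bonds on adjacent carbons of the heterocyclic ring C, C3–OH and C4=O. Both oxygens are delivered in one operation to the C3=C4 double bond of a (2S)-flav-3-ene (2-aryl-2H-chromene) by osmium-catalysed syn-dihydroxylation on the face opposite the C2 aryl group (ring B). The lone C2 stereocentre thus dictates C3, and C4 is then oxidised to the ketone. The precursor carries benzyl ethers on O5 and O7 and a triisopropylsilyl ether on O4′, so that hydrogenolysis later frees only the ring-A phenols and prenylation at O7 cannot stray to O4′. C2 comes from iridium-catalysed allylic etherification, the pyran ring from metathesis.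

Key step: step 8

Assumption: the (Sa,S,S) antipode of the binaphthol-derived N,N-bis(1-phenylethyl)phosphoramidite ligand (L) is taken as the one that gives the (S)-configured branched aryl ether, its mirror image being taken as the ligand that gives (R)-ethers from cinnamyl carbonates. This sense is recalled from the catalyst class and must be confirmed on the first run; should it be opposite, the antipodal ligand is used and nothing else changes.

Remark on descriptors: the CIP label at C2 changes from S (ether, flavene) to R (diol, ketone, target), and that at C3 from S (diol) to R (ketone), only because substituent priorities change. The spatial arrangement is the same throughout.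

Remark on starting material: commercial methyl (E)-4-hydroxycinnamate is used instead of the free acid to save an esterification.

Step 1
Reactants: 1 methyl (E)-4-hydroxycinnamate
Product: 2 methyl (E)-4-(triisopropylsilyloxy)cinnamate
Conditions: TIPSCl (1.2 equiv), imidazole (2.5 equiv), DMF, rt
Reagents that add atoms: triisopropylsilyl chloride, CC(C)[Si](Cl)(C(C)C)C(C)C
Why: Imidazole-promoted silylation of the phenol gives an aryl TIPS ether that should survive hydride, aryloxide, Ru, Os(VIII), DDQ and H2/Pd and is later removed by fluoride.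

Step 2
Reactants: 2 methyl (E)-4-(triisopropylsilyloxy)cinnamate
Product: 3 (E)-3-[4-(triisopropylsilyloxy)phenyl]prop-2-en-1-ol
Conditions: DIBAL-H (2.5 equiv), CH2Cl2, −78 °C to 0 °C; aqueous Rochelle salt
Reagents that add atoms: none
Why: 1,2-Reduction of the conjugated ester by DIBAL-H gives the allylic alcohol and leaves the E alkene and the silyl ether untouched.

Step 3
Reactants: 3 (E)-3-[4-(triisopropylsilyloxy)phenyl]prop-2-en-1-ol
Product: 4 methyl (E)-3-[4-(triisopropylsilyloxy)phenyl]prop-2-en-1-yl carbonate
Conditions: ClCO2Me (1.5 equiv), pyridine (3 equiv), CH2Cl2, 0 °C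
Reagents that add atoms: methyl chloroformate, COC(=O)Cl
Why: O-Acylation of the primary allylic alcohol gives the linear methyl carbonate, the standard electrophile for iridium-catalysed allylic substitution.

Step 4
Reactants: 5 2,4,6-trihydroxybenzaldehyde; 6 benzyl bromide
Product: 7 4,6-bis(benzyloxy)-2-hydroxybenzaldehyde
Conditions: BnBr (2.05 equiv), K2CO3 (2.1 equiv), DMF, 0 °C to rt
Reagents that add atoms: benzyl bromide (6), BrCc1ccccc1
Why: Williamson O-benzylation takes the two non-chelated hydroxyls, while the hydroxyl hydrogen-bonded to the formyl group stays free to become O1 later.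

Step 5
Reactants: 7 4,6-bis(benzyloxy)-2-hydroxybenzaldehyde
Product: 8 3,5-bis(benzyloxy)-2-vinylphenol
Conditions: Ph3PCH3Br (2.5 equiv), KOt-Bu (2.5 equiv), THF, 0 °C to rt; NH4Cl work-up; used at once, kept cold and acid-free
Reagents that add atoms: methyltriphenylphosphonium bromide, C[P+](c1ccccc1)(c1ccccc1)c1ccccc1.[Br-]
Why: Wittig methylenation with excess ylide (one equivalent of base is held by the phenol, which is recovered on work-up) turns the formyl group into the vinyl group needed for metathesis.

Step 6
Reactants: 8 3,5-bis(benzyloxy)-2-vinylphenol; 4 methyl (E)-3-[4-(triisopropylsilyloxy)phenyl]prop-2-en-1-yl carbonate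
Product: 10 (S)-1,5-bis(benzyloxy)-3-({1-[4-(triisopropylsilyloxy)phenyl]prop-2-en-1-yl}oxy)-2-vinylbenzene, via lithium aryloxide 9 (not isolated)
Conditions: LiHMDS (1.0 equiv), THF, 0 °C; then 4 (1.1 equiv), [Ir(cod)Cl]2 (2 mol %), (Sa,S,S)-L (4 mol %, catalyst pre-activated with n-PrNH2), THF, rt, dark; stopped as soon as 4 is consumed
Reagents that add atoms: lithium hexamethyldisilazide, [Li+].C[Si](C)(C)[N-][Si](C)(C)C (supplies only the lithium of intermediate 9; no atom of it remains in 10)
Why: Iridium-catalysed asymmetric allylic etherification, in which the aryloxide oxygen attacks the aryl-substituted terminus of the allyl–iridium species to give the branched ether, the new C–O stereocentre (later C2) being set by the chiral cyclometalated Ir–phosphoramidite catalyst (reagent control).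

Step 7
Reactants: 10 (S)-1,5-bis(benzyloxy)-3-({1-[4-(triisopropylsilyloxy)phenyl]prop-2-en-1-yl}oxy)-2-vinylbenzene
Product: 11 (2S)-5,7-bis(benzyloxy)-2-[4-(triisopropylsilyloxy)phenyl]-2H-chromene
Conditions: second-generation Ru metathesis catalyst [(H2IMes)(PCy3)Cl2Ru=CHPh] (5 mol %), 1,4-benzoquinone (10 mol %), CH2Cl2 (0.01 M), 40 °C, dark
Reagents that add atoms: none
Why: Ring-closing metathesis of the styrenyl and allyl alkenes closes the six-membered pyran ring with loss of ethylene under neutral conditions that do not touch the C2 stereocentre or ionise its doubly activated C–O bond.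

Step 8
Reactants: 11 (2S)-5,7-bis(benzyloxy)-2-[4-(triisopropylsilyloxy)phenyl]-2H-chromene
Product: 13 (2R,3S,4S)-5,7-bis(benzyloxy)-2-[4-(triisopropylsilyloxy)phenyl]chromane-3,4-diol, via cyclic osmate ester 12 (not isolated)
Conditions: OsO4 (2.5 mol %), NMO (1.5 equiv), acetone/THF/H2O, 0 °C to rt, dark; Na2SO3 quench
Reagents that add atoms: osmium tetroxide, O=[Os](=O)(=O)=O (delivers both oxygens); N-methylmorpholine N-oxide, C[N+]1([O-])CCOCC1 (restores the oxide); water, O (hydrolysis of the osmate ester)
Why: Osmium tetroxide adds across the electron-rich styrenic C3=C4 bond in a concerted, suprafacial [3+2] cycloaddition to give the cyclic osmate(VI) ester 12, which is hydrolysed to the cis-diol while NMO returns the metal to Os(VIII); the closest known reaction type is the Upjohn dihydroxylation of 2H-chromenes and flav-3-enes. No ring of the product is closed here (the five-membered osmate ring formed by the cycloaddition is transient); the two new bonds are C3–O and C4–O. C3 is controlled by the existing C2 stereocentre: the 2-aryl group shields its own face of the half-chair pyran ring, so the reagent arrives anti to it and O3 ends up trans to the aryl group, which is the 2,3-trans relationship of the target. C4 is fixed by the syn course of the addition (O4 cis to O3), and its configuration is of no consequence because it is oxidised in step 9. The step needs facial selectivity, secured by the adjacent C2 substituent, and chemoselectivity, secured because C3=C4 is the only alkene present (the prenyl group is introduced only afterwards) and the benzyl and silyl ethers are inert to Os(VIII)/NMO.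

Step 9
Reactants: 13 (2R,3S,4S)-5,7-bis(benzyloxy)-2-[4-(triisopropylsilyloxy)phenyl]chromane-3,4-diol
Product: 14 (2R,3R)-5,7-bis(benzyloxy)-3-hydroxy-2-[4-(triisopropylsilyloxy)phenyl]chroman-4-one
Conditions: DDQ (1.1 equiv), 1,4-dioxane, rt, dark
Reagents that add atoms: none
Why: Chemoselective DDQ dehydrogenation of an activated benzylic alcohol, in which hydride is taken from C4 (its cation is stabilised by the O1/O5/O7-substituted ring A) while the non-benzylic C3 carbinol is inert, so C4 becomes the ketone and C2 and C3 are untouched.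

Step 10
Reactants: 14 (2R,3R)-5,7-bis(benzyloxy)-3-hydroxy-2-[4-(triisopropylsilyloxy)phenyl]chroman-4-one
Product: 15 (2R,3R)-3,5,7-trihydroxy-2-[4-(triisopropylsilyloxy)phenyl]chroman-4-one
Conditions: H2 (1 atm), 10% Pd/C, EtOAc/THF, rt
Reagents that add atoms: none
Why: Catalytic hydrogenolysis cleaves the two benzyl aryl ethers, while the aryl silyl ether, the aryl ketone and the cyclic C2–O bond should survive these mild neutral conditions and no stereocentre is involved.

Step 11
Reactants: 15 (2R,3R)-3,5,7-trihydroxy-2-[4-(triisopropylsilyloxy)phenyl]chroman-4-one; 16 prenyl bromide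
Product: 17 (2R,3R)-3,5-dihydroxy-7-(3-methylbut-2-en-1-yloxy)-2-[4-(triisopropylsilyloxy)phenyl]chroman-4-one
Conditions: prenyl bromide (1.1 equiv), K2CO3 (1.2 equiv), acetone, rt, argon
Reagents that add atoms: prenyl bromide (16), CC(C)=CCBr
Why: Williamson etherification at O7–H, the only acidic, non-chelated phenol left (O5–H is hydrogen-bonded to C4=O, O4′ is silylated, O3–H is an alcohol); with O4′ blocked no quinone methide can open ring C, so C2 is safe under the mild base.

Step 12
Reactants: 17 (2R,3R)-3,5-dihydroxy-7-(3-methylbut-2-en-1-yloxy)-2-[4-(triisopropylsilyloxy)phenyl]chroman-4-one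
Product: 18 7-prenyloxyaromadendrin, (2R,3R)-3,5-dihydroxy-2-(4-hydroxyphenyl)-7-(3-methylbut-2-en-1-yloxy)chroman-4-one
Conditions: TBAF (1.1 equiv), AcOH (1.2 equiv), THF, 0 °C
Reagents that add atoms: none
Why: Fluoride cleavage of the aryl silyl ether, buffered with acetic acid, should leave the acid- and hydrogenation-sensitive prenyl ether and the base-sensitive 3-hydroxy ketone intact.

**Compound list**

1 | methyl (E)-4-hydroxycinnamate | COC(=O)/C=C/c1ccc(O)cc1 | starting material
2 | methyl (E)-4-(triisopropylsilyloxy)cinnamate | COC(=O)/C=C/c1ccc(O[Si](C(C)C)(C(C)C)C(C)C)cc1 | intermediate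
3 | (E)-3-[4-(triisopropylsilyloxy)phenyl]prop-2-en-1-ol | OC/C=C/c1ccc(O[Si](C(C)C)(C(C)C)C(C)C)cc1 | intermediate
4 | methyl (E)-3-[4-(triisopropylsilyloxy)phenyl]prop-2-en-1-yl carbonate | COC(=O)OC/C=C/c1ccc(O[Si](C(C)C)(C(C)C)C(C)C)cc1 | intermediate
5 | 2,4,6-trihydroxybenzaldehyde | O=Cc1c(O)cc(O)cc1O | starting material
6 | benzyl bromide | BrCc1ccccc1 | starting material
7 | 4,6-bis(benzyloxy)-2-hydroxybenzaldehyde | O=Cc1c(O)cc(OCc2ccccc2)cc1OCc1ccccc1 | intermediate
8 | 3,5-bis(benzyloxy)-2-vinylphenol | C=Cc1c(O)cc(OCc2ccccc2)cc1OCc1ccccc1 | intermediate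
9 | lithium 3,5-bis(benzyloxy)-2-vinylphenoxide | [Li+].[O-]c1cc(OCc2ccccc2)cc(OCc2ccccc2)c1C=C | intermediate (not isolated)
10 | (S)-1,5-bis(benzyloxy)-3-({1-[4-(triisopropylsilyloxy)phenyl]prop-2-en-1-yl}oxy)-2-vinylbenzene | C=C[C@H](Oc1cc(OCc2ccccc2)cc(OCc2ccccc2)c1C=C)c1ccc(O[Si](C(C)C)(C(C)C)C(C)C)cc1 | intermediate
11 | (2S)-5,7-bis(benzyloxy)-2-[4-(triisopropylsilyloxy)phenyl]-2H-chromene | c1ccccc1COc1cc(OCc2ccccc2)c2c(c1)O[C@H](c1ccc(O[Si](C(C)C)(C(C)C)C(C)C)cc1)C=C2 | intermediate
12 | cyclic osmate(VI) ester of diol 13 (Os bridging O3 and O4, both anti to the 2-aryl group) | c1ccccc1COc1cc(OCc2ccccc2)c2c(c1)O[C@H](c1ccc(O[Si](C(C)C)(C(C)C)C(C)C)cc1)[C@H]3O[Os](=O)(=O)O[C@@H]23 | intermediate (not isolated)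
13 | (2R,3S,4S)-5,7-bis(benzyloxy)-2-[4-(triisopropylsilyloxy)phenyl]chromane-3,4-diol (2,3-trans-3,4-cis) | c1ccccc1COc1cc(OCc2ccccc2)c2c(c1)O[C@H](c1ccc(O[Si](C(C)C)(C(C)C)C(C)C)cc1)[C@@H](O)[C@H]2O | intermediate
14 | (2R,3R)-5,7-bis(benzyloxy)-3-hydroxy-2-[4-(triisopropylsilyloxy)phenyl]chroman-4-one | c1ccccc1COc1cc(OCc2ccccc2)c2c(c1)O[C@H](c1ccc(O[Si](C(C)C)(C(C)C)C(C)C)cc1)[C@@H](O)C2=O | intermediate
15 | (2R,3R)-3,5,7-trihydroxy-2-[4-(triisopropylsilyloxy)phenyl]chroman-4-one | Oc1cc(O)c2c(c1)O[C@H](c1ccc(O[Si](C(C)C)(C(C)C)C(C)C)cc1)[C@@H](O)C2=O | intermediate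
16 | prenyl bromide (1-bromo-3-methylbut-2-ene) | CC(C)=CCBr | starting material
17 | (2R,3R)-3,5-dihydroxy-7-(3-methylbut-2-en-1-yloxy)-2-[4-(triisopropylsilyloxy)phenyl]chroman-4-one | CC(C)=CCOc1cc(O)c2c(c1)O[C@H](c1ccc(O[Si](C(C)C)(C(C)C)C(C)C)cc1)[C@@H](O)C2=O | intermediate
18 | 7-prenyloxyaromadendrin, (2R,3R)-3,5-dihydroxy-2-(4-hydroxyphenyl)-7-(3-methylbut-2-en-1-yloxy)chroman-4-one | CC(C)=CCOc1cc(O)c2c(c1)O[C@H](c1ccc(O)cc1)[C@@H](O)C2=O | target

**Step count.** Total: 12 steps. Longest linear sequence: 10 steps (steps 1–3, then 6–12); the other branch (steps 4–5) joins at step 6.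

**Steps most likely to fail, with fallbacks**

1. Step 8 (key step). What may go wrong: incomplete facial discrimination by the C2 aryl group, or slow hydrolysis of the hindered osmate ester so that the electron-rich diol is oxidised further. The fallback sets out from 11 and returns at 14. Epoxidation with dimethyldioxirane in acetone at −20 °C, again from the face anti to the aryl group, should give the (2R,3S,4S)-3,4-epoxyflavan F1. This trialkoxybenzylic epoxide is opened by water at C4 (aqueous acetone, NaHCO3) to the 3,4-diol as a mixture of C4 epimers, namely 13 and its (4R)-epimer F2, with O3 already fixed trans to the aryl group by the epoxidation. Both epimers converge on 14 under the DDQ conditions of step 9, because C4 becomes trigonal.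

2. Step 6. What may go wrong: erosion of enantiomeric purity and of the branched regiochemistry, because the catalyst can re-ionise the doubly activated benzylic–allylic aryl ether once it has formed. The fallback sets out from 8 and 4 and returns at 11. Aryloxide 9 is allylated without asymmetric induction using the achiral, branched-selective catalyst [Ir(cod)Cl]2/P(OPh)3 (THF, rt) to give the racemic ether F3. Ring-closing metathesis under the conditions of step 7 gives the racemic flavene F4. The enantiomers are then separated by preparative chromatography on a polysaccharide-carbamate chiral stationary phase, the (2S)-enantiomer being 11.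

3. Step 9. What may go wrong: sluggish hydride abstraction, since in the favoured half-chair the C4–OH is pseudo-axial next to the peri O5-benzyl group and the C4–H bond lies close to the plane of ring A; this leaves time for acid-promoted ionisation at C4 or over-oxidation. The fallback sets out from 13 and returns at 14 by protection, oxidation and deprotection. TBSCl/imidazole (DMF, 0 °C) should silylate the less hindered equatorial C3–OH to give the 3-O-TBS ether F5. The periodinane DMP (NaHCO3, CH2Cl2), which needs no benzylic activation, oxidises the remaining C4–OH to the silyloxy ketone F6. HCl in MeOH (0 °C to rt) then removes the alkyl TBS ether while the aryl TIPS ether stays, giving 14.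

Further compounds
F1 | step 8 | (2R,3S,4S)-5,7-bis(benzyloxy)-3,4-epoxy-2-[4-(triisopropylsilyloxy)phenyl]chromane (epoxide oxygen anti to the 2-aryl group) | c1ccccc1COc1cc(OCc2ccccc2)c2c(c1)O[C@H](c1ccc(O[Si](C(C)C)(C(C)C)C(C)C)cc1)[C@H]3O[C@@H]23
F2 | step 8 | (2R,3S,4R)-5,7-bis(benzyloxy)-2-[4-(triisopropylsilyloxy)phenyl]chromane-3,4-diol (2,3-trans-3,4-trans; C4 epimer of 13) | c1ccccc1COc1cc(OCc2ccccc2)c2c(c1)O[C@H](c1ccc(O[Si](C(C)C)(C(C)C)C(C)C)cc1)[C@@H](O)[C@@H]2O
F3 | step 6 | racemic 1,5-bis(benzyloxy)-3-({1-[4-(triisopropylsilyloxy)phenyl]prop-2-en-1-yl}oxy)-2-vinylbenzene | C=CC(Oc1cc(OCc2ccccc2)cc(OCc2ccccc2)c1C=C)c1ccc(O[Si](C(C)C)(C(C)C)C(C)C)cc1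
F4 | step 6 | racemic 5,7-bis(benzyloxy)-2-[4-(triisopropylsilyloxy)phenyl]-2H-chromene | c1ccccc1COc1cc(OCc2ccccc2)c2c(c1)OC(c1ccc(O[Si](C(C)C)(C(C)C)C(C)C)cc1)C=C2
F5 | step 9 | (2R,3S,4S)-5,7-bis(benzyloxy)-3-(tert-butyldimethylsilyloxy)-2-[4-(triisopropylsilyloxy)phenyl]chroman-4-ol | c1ccccc1COc1cc(OCc2ccccc2)c2c(c1)O[C@H](c1ccc(O[Si](C(C)C)(C(C)C)C(C)C)cc1)[C@@H](O[Si](C)(C)C(C)(C)C)[C@H]2O
F6 | step 9 | (2R,3R)-5,7-bis(benzyloxy)-3-(tert-butyldimethylsilyloxy)-2-[4-(triisopropylsilyloxy)phenyl]chroman-4-one | c1ccccc1COc1cc(OCc2ccccc2)c2c(c1)O[C@H](c1ccc(O[Si](C(C)C)(C(C)C)C(C)C)cc1)[C@@H](O[Si](C)(C)C(C)(C)C)C2=O
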